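Product stops growing in the elm and alder runs: from 12.0 h to 20.0 h the substrate left stays within the scatter, yet partner remains. We read that as a catalyst dying on its own clock.

in all of them: left-handed substrate 0.80 M; right-handed substrate 0.80 M; impurity 0.19 mM

| run | partner | free catalyst | remark | time |
|---|---|---|---|---|
| elm | 2.4 M | 0.54 mM | run made earlier |  |
| alder | 2.4 M | 1.2 mM | run made earlier |  |
| flask | 2.40 M | 0.80 mM |  | 25 h |

- elm (time / h: left-handed substrate / %, right-handed substrate / %): 1.00: 40.7, 37.2; 3.00: 26.7, 24.6; 6.00: 19.2, 17.7; 8.00: 17.3, 16.8; 12.0: 15.7, 15.3; 15.0: 14.5, 15.2; 20.0: 15.5, 14.7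
- alder (time / h: left-handed substrate / %, right-handed substrate / %): 1.50: 18.6, 15.6; 2.50: 11.4, 8.6; 4.00: 5.8, 6.3; 6.00: 4.9, 4.3; 8.00: 4.4, 3.7; 12.0: 4.0, 3.7; 20.0: 4.6, 3.9

(scatter of a reading: 0.5 percentage points)

- free catalyst is single-handed; left-handed substrate and right-handed substrate are mirror images of each other, charged as a racemate, each of them at the stated concentration
- steps thought possible: free catalyst + left-handed substrate <-> catalyst intermediate A; free catalyst + right-handed substrate <-> catalyst intermediate B; partner + catalyst intermediate A -> free catalyst + left-handed product; partner + catalyst intermediate B -> free catalyst + right-handed product; left-handed substrate <-> right-handed substrate; free catalyst + impurity -> spent catalyst A; free catalyst -> spent catalyst B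
- an excess is the difference of the two amounts in percent of their sum
- an excess is below zero if the other one leads

- part of the left-handed substrate and right-handed substrate charged together that has reacted at 25 h
- excess of left-handed product over right-handed product in the product at 25 h
- excess of right-handed substrate over left-handed substrate among what is left of the two at 25 h

1. Let s be the substrate left, both hands together, and a the catalyst charge minus the impurity charge, taking one catalyst lost per impurity. Elm gives 0.350 mM, alder 1.01 mM, this flask 0.610 mM. Read up to the first reading of each run, −ln s per hour is 0.250 h⁻¹ in elm and 0.715 h⁻¹ in alder, a ratio of 2.86, near the ratio of a, 2.89.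

2. Freeze the partner, and s falls pseudo-first-order. Then −ln s at the stall, per mM of a, is a constant.

3. Elm's last reading has s = 30.2%, so its reach D, that −ln s at the stall per mM of a, reads 3.42 mM⁻¹. Alder's last reading has s = 8.50%, so D reads 2.44 mM⁻¹. The reach reads smaller in alder, where by the balance partner ends at 39.0% of its charge against elm's 53.5%.

4. Two extreme flasks follow. With elm's reach this flask converts 87.6%, with alder's 77.4%. Its a lies between theirs, so we take D linearly in a: 3.03 mM⁻¹, hence our estimate c = 84.2%.

The forecast, holding that “the impurity quickly kills about one catalyst per impurity”, gave c = 83%, eP = −6%, eS = −1.5%.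

The flask gives c = 83.9%, eP = −9.76%, eS = 0%.

    free catalyst + left-handed substrate ⇌ catalyst intermediate A (K = 1.08 M⁻¹, k = 64.6 M⁻¹ s⁻¹)
    free catalyst + right-handed substrate ⇌ catalyst intermediate B (K = 2.98 M⁻¹, k = 32.8 M⁻¹ s⁻¹)
    partner + catalyst intermediate A → free catalyst + left-handed product (k = 0.306 M⁻¹ s⁻¹)
    partner + catalyst intermediate B → free catalyst + right-handed product (k = 0.151 M⁻¹ s⁻¹)
    left-handed substrate ⇌ right-handed substrate (k = 6.99 × 10⁻⁵ s⁻¹)
    free catalyst + impurity → spent catalyst A (k = 426 M⁻¹ s⁻¹)
    free catalyst → spent catalyst B (k = 1.85 × 10⁻⁴ s⁻¹)

The flask's reach is 2.99 mM⁻¹, between alder's and elm's. The neighbour charged with 4.8 × 10⁻⁴ M of impurity keeps a = 0.320 mM, close to elm's, so elm's reach gives 66.5%; that neighbour reached 67.6%. The reach speaks of how much reacts, not of which hand: the product of this flask leans right-handed mainly because catalyst intermediate A runs back to free catalyst and left-handed substrate, and in the run with that backward step taken away eP goes from −9.76% to 50.4%.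

The numbers in the tables come from a simulation for substances that don't exist.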